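Count the chains.

| setting | east | south-east | eta | gamma |
|---|---|---|---|---|
| L | 0.10 M | 0.40 M | 0.20 M | 0.20 M |
| Q | 2 mM | 2 mM | 2.0 mM | 2.0 mM |
| X | 0.26 mM | 0.26 mM | 0.26 mM | 0.26 mM |
| remark | run made earlier | run made earlier |  |  |
| time |  |  | 4.0 min | 12 min |

- east (time / min: G / %): 0.417: 2; 1.00: 9; 2.00: 20; 3.00: 27
- south-east (time / min: G / %): 0.833: 7; 1.50: 18; 2.50: 26; 3.00: 34

(scatter of a reading: 2 percentage points)

- the average divides the monomer in chains by the number of chains begun, living and dead together
- the earlier runs do not show the number of chains; that part of a forecast is a guess

- which of the two ends with the longer chains by the average number of monomer units in a chain (chains begun, living or dead) ("neither" if they lie within 10%) (eta / gamma / neither)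
- average number of monomer units in a chain (chains begun, living or dead) at the end, eta
- average number of monomer units in a chain (chains begun, living or dead) at the end, gamma

X is the smaller charge, at 0.26 mM against 2.0 mM of Q. The earlier runs do not show the chain count, so my own assumption is that X is the limiting reagent in a one-to-one loss of Q and that each Q remaining begins one chain. That gives 1.74 mM of chains in eta and in gamma. The L charged over those chains is 115, the ceiling length, the monomer units per chain once G holds the whole charge. The average length is then the ceiling length times the fraction of L in G.

One number is not enough, since eta and gamma share it. Time enters through the fraction. The east and south-east runs have ceilings of 57.5 and 230, yet at 3.00 min they read 27% and 34%, so I take them as one curve, with a gap of 7 percentage points against a scatter of 2 points on each reading. Their mean, 30.5%, gives a first-order rate of 0.121 min⁻¹, a value read from scattered readings. Eta then reaches 38.4% and gamma 76.7%, an extrapolation beyond the readings. My lengths are 44.2 for eta and 88.1 for gamma, which is twice as long.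

The forecast also says gamma, with 42 (33 to 55) for eta and 81 (60 to 105) for gamma, lower than mine. It states: “The chain count is a guess”.

    L + Q → D + G (k = 0.240 L mol⁻¹ s⁻¹)
    L + D → G + D, rate k2*[D]*[L] (k = 1.50 L mol⁻¹ s⁻¹)
    Q + X → E (k = 990 L mol⁻¹ s⁻¹)

The flask gives 50.6 for eta and 96.5 for gamma, so gamma ends longer. At 4.00 min, eta holds the living end D at 0.00174 M, the reckoned chain count, while its G stands at 44.0% against my 38.4%. The ceiling length times that G is 50.6. With 0.0010 M of X and the rest as in gamma, the neighbour's ceiling is 200. Its G of 65.2% makes 130, and that flask ends at 130.

(The numbers in the tables are simulated for an exercise; noise was put on by code.)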